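The numbers in the tables stem from a simulated flask for an exercise, and the scatter is random.

A flask cannot trap more open intermediate than it has capture agent, since the step takes one of each. In amber, 0.0600 mM of capture agent meets 0.20 mM of starting material, so at most 30.0% of that charge can end up trapped. I call this share the capture ceiling: charged c(capture agent) over charged c(starting material).

| flask | starting material | reagent | capture agent | free catalyst | temperature | remark | time |
|---|---|---|---|---|---|---|---|
| winter | 0.20 mM | 1.1 equiv | 0.060 mM | 0.013 mol% | −40 °C | run made earlier |  |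
| dawn | 0.20 mM | 1.1 equiv | 0.060 mM | 0.026 mol% | 0 °C | run made earlier |  |
| midnight | 0.20 mM | 1.1 equiv | 0.060 mM | 0.054 mol% | −40 °C | run made earlier |  |
| summer | 0.20 mM | 1.1 equiv | 0.029 mM | 0.051 mol% | 0 °C | run made earlier |  |
| grey | 0.20 mM | 1.10 equiv | 0.0150 mM | 0.015 mol% | 5 °C |  | 3.0 min |
| amber | 0.20 mM | 1.10 equiv | 0.0600 mM | 0.051 mol% | 5 °C |  | 3.0 min |
| red | 0.060 mM | 3.30 equiv | 0.0600 mM | 0.051 mol% | 20 °C |  | 3.0 min |
| teal | 0.40 mM | 1.10 equiv | 0.0600 mM | 0.051 mol% | −35 °C |  | 3.0 min |
| green | 0.060 mM | 1.10 equiv | 0.0600 mM | 0.051 mol% | 35 °C |  | 3.0 min |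

winter run (percent of the starting material charged)

| time / min | target / % | trapped intermediate / % | starting material / % |
|---|---|---|---|
| 1.50 | 1.0 | 0 | 94.7 |
| 3.00 | 1.3 | 0.5 | 90.7 |
| 6.00 | 3.9 | 1.7 | 82.3 |
| 10.0 | 7.9 | 4.1 | 74.0 |
| 20.0 | 17.6 | 11.0 | 57.3 |

dawn run (percent of the starting material charged)

| time / s | target / % | trapped intermediate / % | starting material / % |
|---|---|---|---|
| 12.0 | 0.2 | 1.0 | 89.5 |
| 30.0 | 0.8 | 5.0 | 77.7 |
| 60.0 | 3.4 | 13.6 | 61.9 |
| 90.0 | 6.2 | 20.2 | 49.8 |
| 120 | 8.9 | 24.0 | 39.3 |

midnight run (percent of the starting material charged)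

| time / min | target / % | trapped intermediate / % | starting material / % |
|---|---|---|---|
| 1.50 | 3.5 | 1.0 | 81.7 |
| 3.00 | 10.9 | 1.8 | 70.8 |
| 6.00 | 25.0 | 4.7 | 52.8 |
| 10.0 | 40.5 | 7.8 | 35.7 |
| 20.0 | 65.0 | 13.3 | 12.7 |

summer run (percent of the starting material charged)

| time / s | target / % | trapped intermediate / % | starting material / % |
|---|---|---|---|
| 12.0 | 0.8 | 1.0 | 82.2 |
| 30.0 | 4.0 | 5.0 | 63.3 |
| 60.0 | 10.9 | 10.0 | 42.0 |
| 90.0 | 17.6 | 12.4 | 29.0 |
| 120 | 24.6 | 13.1 | 19.7 |

(standard deviation of a reading: 0.3 percentage points)

- steps under discussion: starting material + free catalyst -> free catalyst + open intermediate; free catalyst + open intermediate <-> catalyst intermediate; reagent + catalyst intermediate -> free catalyst + target; open intermediate + capture agent -> trapped intermediate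

- the flasks put in order of share of target in all that became target or trapped intermediate, best first, at 3.0 min (grey / amber / red / teal / green)
- the same order at 12 min (grey / amber / red / teal / green)
- the share of target in all that became target or trapped intermediate of the flask you put first, at 3.0 min
- the share of target in all that became target or trapped intermediate of the flask you put last, at 3.0 min

**Capture charge.** By hand, less capture agent lowers the ceiling in proportion. Summer's ceiling of 14.5% is half of dawn's 30.0%. Summer's trapped intermediate reads 12.4% at 90.0 s and 13.1% at 120 s, flattening below that ceiling, while dawn's climbs from 20.2% to 24.0% over the same times. The new ceilings are 7.50% for grey, 15.0% for teal, 30.0% for amber, and 100% for red and 100% for green.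

**Temperature.** By hand, warming shifts the share towards whichever route gains more. Winter, at −40 °C, has half the loading of dawn at 0 °C, yet its last reading gives a target share of 61.5%, higher than dawn's 27.1%. So cold favours target, and teal is the coldest flask at −35 °C.

**Catalyst loading.** By hand, a rate first order in catalyst scales with the loading. From winter to midnight the loading grows 4.15 times, while the target reading grows 8.38 times at 3.00 min and 3.69 times at 20.0 min, when midnight's starting material reads 12.7%. So I read no single order from these two runs, only more target with more catalyst.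

**Starting material.** By hand, at one loading, c(starting material) carries the catalyst concentration with it. Teal therefore holds 6.67 times the catalyst per litre of green, against the same c(capture agent).

**My reckoning.** The ceiling bounds trapped intermediate at every moment of a run, 3.0 min included. I put teal first, since it is colder than grey and holds more catalyst per litre. Then I rank by ceiling: grey at 7.50%, amber at 30.0%, and red and green at 100%. Red and green share one c(starting material), but green is warmer and has a third of red's reagent equivalents, so I put green last.

**The forecast.** It gives teal > grey > amber > red > green at 3.0 min and teal > grey > amber > red > green at 12 min, with 84% for the first flask and 4% for the last: “Selectivity therefore favours cold, concentrated, catalyst-rich flasks with little capture agent.” Its order is the same as mine.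

**The result.** The flasks give teal > grey > amber > red > green at 3.0 min and teal > grey > amber > red > green at 12 min, with teal at 91.6% and green at 1.44%.

    starting material + free catalyst → free catalyst + open intermediate (k = 2.20 × 10⁵ L mol⁻¹ s⁻¹, Ea = 26.0 kJ mol⁻¹)
    free catalyst + open intermediate ⇌ catalyst intermediate (K = 4800 L mol⁻¹, k = 4.10 × 10⁶ L mol⁻¹ s⁻¹, Ea = 22.0 kJ mol⁻¹, ΔH = −18.0 kJ mol⁻¹)
    reagent + catalyst intermediate → free catalyst + target (k = 93000 L mol⁻¹ s⁻¹, Ea = 19.0 kJ mol⁻¹)
    open intermediate + capture agent → trapped intermediate (k = 490 L mol⁻¹ s⁻¹, Ea = 41.0 kJ mol⁻¹)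
    (constants at 5 °C)

**Neighbour flask.** Amber's trapped intermediate reads 29.9% at 3.00 min, at its ceiling of 30.0%, with 0.437% of its capture agent left. The neighbour is green with c(capture agent) cut to 0.015 mM, which puts the ceiling at 25.0%. Capture agent is now the limiting reagent of the trapping step, with 0% of it left at 3.00 min. Trapped intermediate reads 25.0%, at that ceiling, open intermediate holds 64.3%, target stands at 7.32%, and the share of target reads 22.6%.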